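**Plan**

- Retrosynthesis: the ester C–O bond to the feruloyl group is cut first, then the two C–C bonds from the stereocentres to the two CH2O carbons, then the central C=C bond, which leads back to two eugenol units.
- Forward: silylated eugenol is dimerised by self-metathesis; the (E)-alkene takes up two CO and two MeOH on palladium; the diester is reduced, mono-acylated with silylated ferulic acid and desilylated. No ring is formed at any stage.
- Enabling feature: the chain ArCH2–CH–CH–CH2Ar between the two 4-hydroxy-3-methoxyphenyl rings is symmetric about its central bond. Each central carbon carries one CH2O carbon, with like (R,R) configuration, which is the outcome of adding two one-carbon groups to the same face of an (E)-alkene.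
- Stereochemistry: the relative configuration comes from the (E)-geometry and syn addition; the absolute configuration comes from a chiral 2,2'-bis(oxazoline) on palladium that selects one of the two enantiotopic alkene faces. No later step touches the stereocentres.

Key step: step 3

Assumption: the sense of induction of the ligand in step 3 cannot be predicted with confidence; the route is written for the ligand antipode that favours the (2R,3R)-diester.

**Route**

Step 1
Reactants: 1 eugenol
Product: 2 (4-allyl-2-methoxyphenoxy)triisopropylsilane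
Conditions: i-Pr3SiCl, imidazole, DMF, rt
Reagents that add atoms: triisopropylsilyl chloride, CC(C)[Si](Cl)(C(C)C)C(C)C
Why: Imidazole-mediated silyl ether formation at the only nucleophilic site, giving an aryl triisopropylsilyl ether that should survive the carbonylation, the hydride reduction and the esterification and fall to fluoride at the end.

Step 2
Reactants: 2 (4-allyl-2-methoxyphenoxy)triisopropylsilane (two molecules)
Product: 3 (E)-1,4-bis[3-methoxy-4-(triisopropylsilyloxy)phenyl]but-2-ene
Conditions: second-generation Grubbs catalyst (H2IMes)(PCy3)Cl2Ru=CHPh (2 mol%), 1,4-benzoquinone (10 mol%), CH2Cl2, 40 °C, argon sweep; E-isomer purified by crystallisation or AgNO3-impregnated silica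
Reagents that add atoms: none
Why: Olefin self-metathesis of a terminal allylarene, driven by loss of ethylene and expected to equilibrate toward the (E)-alkene by secondary metathesis, with benzoquinone suppressing ruthenium hydride-mediated double-bond migration.

Step 3
Reactants: 3 (E)-1,4-bis[3-methoxy-4-(triisopropylsilyloxy)phenyl]but-2-ene; 4 carbon monoxide (two molecules); 5 methanol (two molecules)
Product: 6 dimethyl (2R,3R)-2,3-bis[3-methoxy-4-(triisopropylsilyloxy)benzyl]butanedioate
Conditions: Pd(OCOCF3)2 (5 mol%), C2-symmetric 4,4'-di-tert-butyl-4,4',5,5'-tetrahydro-2,2'-bioxazole (6 mol%; the antipode that gives 6), p-benzoquinone (1.5 equiv), TsOH·H2O (2 mol%), CO (10 bar), MeOH–THF (1:1), 20 °C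
Reagents that add atoms: carbon monoxide (compound 4), [C-]#[O+]; methanol (compound 5), CO
Why: Proposed new method: a methoxycarbonyl–palladium species formed from the divalent palladium trifluoroacetate complex, CO and MeOH should add syn across the coordinated alkene of 3, CO should then insert into the new alkyl–palladium bond with retention, and methanolysis of the acyl should release 6 and zerovalent palladium, which p-benzoquinone returns to divalent palladium. The closest known reaction type is the oxidative bis-alkoxycarbonylation of 1,2-disubstituted alkenes on divalent palladium with α-diimine ligands and benzoquinone, which is syn-specific but racemic, together with its enantioselective form on styrenes with chiral chelating ligands; the 2,2'-bis(oxazoline) is the C2-symmetric chiral counterpart of those α-diimines. No ring closes. Both new stereocentres arise in the single syn insertion: their relative (like) configuration is fixed by the (E)-geometry, and their absolute configuration by the tert-butyl groups of the ligand, which should allow only one of the two enantiotopic alkene faces to sit next to the methoxycarbonyl group. The two alkene carbons are equivalent, so no regiochemical question arises; the step needs face selection and CO insertion faster than β-hydride elimination toward the benzylic CH2, which CO pressure, the cis-chelating ligand and chelation of the alkyl–palladium by the first ester carbonyl should secure, while benzoquinone also intercepts palladium hydride that would move the double bond.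

Step 4
Reactants: 6 dimethyl (2R,3R)-2,3-bis[3-methoxy-4-(triisopropylsilyloxy)benzyl]butanedioate
Product: 7 (2R,3R)-2,3-bis[3-methoxy-4-(triisopropylsilyloxy)benzyl]butane-1,4-diol
Conditions: LiAlH4, THF, 0 °C; H2O, aq. NaOH work-up
Reagents that add atoms: none
Why: Aluminium hydride reduction of both esters to primary alcohols, under which the α-stereocentres should not enolise and the hindered aryl silyl ethers should persist at 0 °C.

Step 5
Reactants: 8 ferulic acid
Product: 10 (E)-3-[3-methoxy-4-(triisopropylsilyloxy)phenyl]prop-2-enoic acid, via silyl ester 9 (not isolated)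
Conditions: i-Pr3SiCl (2.2 equiv), imidazole, DMF, rt; then K2CO3, MeOH–THF–H2O, 0 °C; 1 M HCl to pH 3
Reagents that add atoms: triisopropylsilyl chloride, CC(C)[Si](Cl)(C(C)C)C(C)C
Why: Exhaustive silylation followed by chemoselective hydrolysis of the silyl ester, which has carboxylate as leaving group and should cleave well before the aryl silyl ether.

Step 6
Reactants: 7 (2R,3R)-2,3-bis[3-methoxy-4-(triisopropylsilyloxy)benzyl]butane-1,4-diol; 10 (E)-3-[3-methoxy-4-(triisopropylsilyloxy)phenyl]prop-2-enoic acid
Product: 11 (2R,3R)-4-hydroxy-2,3-bis[3-methoxy-4-(triisopropylsilyloxy)benzyl]butyl (E)-3-[3-methoxy-4-(triisopropylsilyloxy)phenyl]prop-2-enoate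
Conditions: DCC (1.1 equiv to 10), DMAP (0.1 equiv), CH2Cl2, 0 °C to rt; 7 in twofold excess, 10 added slowly; excess 7 recovered by chromatography
Reagents that add atoms: none
Why: Steglich esterification in which the two hydroxyl groups of the C2-symmetric diol are homotopic, so mono-acylation can give only one compound and the excess of diol should hold back the bis-ester.

Step 7
Reactants: 11 (2R,3R)-4-hydroxy-2,3-bis[3-methoxy-4-(triisopropylsilyloxy)benzyl]butyl (E)-3-[3-methoxy-4-(triisopropylsilyloxy)phenyl]prop-2-enoate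
Product: 12 hanultarin
Conditions: Bu4NF (3.3 equiv), AcOH (3.3 equiv), THF, 0 °C
Reagents that add atoms: none
Why: Fluoride-induced cleavage of the three aryl silyl ethers, buffered with acetic acid so that the phenoxides are protonated at once and the enoate ester, the (E)-alkene and the stereocentres should remain untouched.

**Compound list**

1 | eugenol (4-allyl-2-methoxyphenol) | C=CCc1ccc(O)c(OC)c1 | starting material
2 | (4-allyl-2-methoxyphenoxy)triisopropylsilane | C=CCc1ccc(O[Si](C(C)C)(C(C)C)C(C)C)c(OC)c1 | intermediate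
3 | (E)-1,4-bis[3-methoxy-4-(triisopropylsilyloxy)phenyl]but-2-ene | COc1cc(C/C=C/Cc2ccc(O[Si](C(C)C)(C(C)C)C(C)C)c(OC)c2)ccc1O[Si](C(C)C)(C(C)C)C(C)C | intermediate
4 | carbon monoxide | [C-]#[O+] | starting material
5 | methanol | CO | starting material
6 | dimethyl (2R,3R)-2,3-bis[3-methoxy-4-(triisopropylsilyloxy)benzyl]butanedioate | COC(=O)[C@H](Cc1ccc(O[Si](C(C)C)(C(C)C)C(C)C)c(OC)c1)[C@H](C(=O)OC)Cc1ccc(O[Si](C(C)C)(C(C)C)C(C)C)c(OC)c1 | intermediate
7 | (2R,3R)-2,3-bis[3-methoxy-4-(triisopropylsilyloxy)benzyl]butane-1,4-diol | OC[C@H](Cc1ccc(O[Si](C(C)C)(C(C)C)C(C)C)c(OC)c1)[C@H](CO)Cc1ccc(O[Si](C(C)C)(C(C)C)C(C)C)c(OC)c1 | intermediate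
8 | ferulic acid ((E)-3-(4-hydroxy-3-methoxyphenyl)prop-2-enoic acid) | COc1cc(/C=C/C(=O)O)ccc1O | starting material
9 | triisopropylsilyl (E)-3-[3-methoxy-4-(triisopropylsilyloxy)phenyl]prop-2-enoate | COc1cc(/C=C/C(=O)O[Si](C(C)C)(C(C)C)C(C)C)ccc1O[Si](C(C)C)(C(C)C)C(C)C | intermediate
10 | (E)-3-[3-methoxy-4-(triisopropylsilyloxy)phenyl]prop-2-enoic acid | COc1cc(/C=C/C(=O)O)ccc1O[Si](C(C)C)(C(C)C)C(C)C | intermediate
11 | (2R,3R)-4-hydroxy-2,3-bis[3-methoxy-4-(triisopropylsilyloxy)benzyl]butyl (E)-3-[3-methoxy-4-(triisopropylsilyloxy)phenyl]prop-2-enoate | COc1cc(/C=C/C(=O)OC[C@H](Cc2ccc(O[Si](C(C)C)(C(C)C)C(C)C)c(OC)c2)[C@H](CO)Cc2ccc(O[Si](C(C)C)(C(C)C)C(C)C)c(OC)c2)ccc1O[Si](C(C)C)(C(C)C)C(C)C | intermediate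
12 | hanultarin ((2R,3R)-4-hydroxy-2,3-bis(4-hydroxy-3-methoxybenzyl)butyl (E)-3-(4-hydroxy-3-methoxyphenyl)prop-2-enoate) | COc1cc(/C=C/C(=O)OC[C@H](Cc2ccc(O)c(OC)c2)[C@H](CO)Cc2ccc(O)c(OC)c2)ccc1O | target

**Step count**

Total steps: 7. Longest linear sequence: 6 steps (steps 1, 2, 3, 4, 6 and 7); step 5 is a one-step side branch.

**Steps most likely to fail, with fallbacks**

1. Step 3. The ligand may discriminate poorly between the two alkene faces, and β-hydride elimination toward the benzylic CH2 or migration of the double bond into conjugation may outrun CO insertion. The fallback builds the same C2-symmetric core by known auxiliary chemistry; it sets out from acid 10 and returns at diol 7, bypassing steps 3 and 4. Hydrogenation of 10 (H2, 10% Pd/C, EtOAc) should give 3-[3-methoxy-4-(triisopropylsilyloxy)phenyl]propanoic acid F1. Activation as the mixed pivalic anhydride and N-acylation of (S)-4-isopropyl-1,3-oxazolidin-2-one (t-BuCOCl, Et3N, LiCl, THF) should give (4S)-4-isopropyl-3-{3-[3-methoxy-4-(triisopropylsilyloxy)phenyl]propanoyl}-1,3-oxazolidin-2-one F2. Oxidative homocoupling of its lithium enolate (LiN(i-Pr)2, THF, −78 °C, then PhI(OAc)2 or TiCl4) should give (4S,4'S)-3,3'-{(2R,3R)-2,3-bis[3-methoxy-4-(triisopropylsilyloxy)benzyl]butanedioyl}bis(4-isopropyl-1,3-oxazolidin-2-one) F3. Each auxiliary shields one enolate face, in the same sense as in Evans alkylation, so the (S)-auxiliary is expected to deliver the (R,R)-dimer. Reductive cleavage of both imides (LiBH4, THF–MeOH, 0 °C) should then give diol 7 and free the auxiliary for re-use.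

2. Step 6. The second hydroxyl group may be acylated about as fast as the first, so that bis-ester and unreacted diol dominate and material is lost in recycling. The fallback tells the two hydroxyl groups apart through a cyclic acetal; it sets out from diol 7 and returns at 11. Acetalisation of 7 with 4-methoxybenzaldehyde dimethyl acetal (PPTS, CH2Cl2, rt) should give (5R,6R)-2-(4-methoxyphenyl)-5,6-bis[3-methoxy-4-(triisopropylsilyloxy)benzyl]-1,3-dioxepane F4; its acetal carbon is no stereocentre because the two ring arms are identical. Reductive opening (i-Bu2AlH, CH2Cl2, −78 to 0 °C) should give (2R,3R)-4-[(4-methoxybenzyl)oxy]-2,3-bis[3-methoxy-4-(triisopropylsilyloxy)benzyl]butan-1-ol F5, with exactly one free hydroxyl. Steglich esterification with 10 (DCC, DMAP, CH2Cl2) should give (2R,3R)-4-[(4-methoxybenzyl)oxy]-2,3-bis[3-methoxy-4-(triisopropylsilyloxy)benzyl]butyl (E)-3-[3-methoxy-4-(triisopropylsilyloxy)phenyl]prop-2-enoate F6. Oxidative removal of the 4-methoxybenzyl ether (DDQ, CH2Cl2–pH 7 buffer, 0 °C) should give 11, which goes on to step 7.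

3. Step 2. E selectivity may be incomplete, in which case the (Z)-alkene would pass on as the meso diester, and ruthenium hydride species may move the double bond into conjugation with the arene. The fallback makes the alkene by an E-selective olefination without metathesis; it sets out from 2 and returns at 3. Oxidative cleavage of 2 (K2OsO4·2H2O cat., NaIO4, 2,6-lutidine, dioxane–H2O) should give 2-[3-methoxy-4-(triisopropylsilyloxy)phenyl]acetaldehyde F7. Reduction of half of it (NaBH4, MeOH, 0 °C) should give 2-[3-methoxy-4-(triisopropylsilyloxy)phenyl]ethanol F8. Mitsunobu reaction with 1-phenyl-1H-tetrazole-5-thiol (PPh3, DIAD, THF) should give 5-({2-[3-methoxy-4-(triisopropylsilyloxy)phenyl]ethyl}sulfanyl)-1-phenyl-1H-tetrazole F9. Oxidation ((NH4)6Mo7O24·4H2O, H2O2, EtOH) should give 5-({2-[3-methoxy-4-(triisopropylsilyloxy)phenyl]ethyl}sulfonyl)-1-phenyl-1H-tetrazole F10. Julia–Kocienski olefination of metalated F10 with the other half of F7 (KN(SiMe3)2, DME, −60 °C to rt, aldehyde added to the preformed sulfonyl anion to limit enolisation) should give (E)-alkene 3.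

**Further compounds**

F1 | step 3 | 3-[3-methoxy-4-(triisopropylsilyloxy)phenyl]propanoic acid | COc1cc(CCC(=O)O)ccc1O[Si](C(C)C)(C(C)C)C(C)C
F2 | step 3 | (4S)-4-isopropyl-3-{3-[3-methoxy-4-(triisopropylsilyloxy)phenyl]propanoyl}-1,3-oxazolidin-2-one | CC(C)[C@H]1COC(=O)N1C(=O)CCc1ccc(O[Si](C(C)C)(C(C)C)C(C)C)c(OC)c1
F3 | step 3 | (4S,4'S)-3,3'-{(2R,3R)-2,3-bis[3-methoxy-4-(triisopropylsilyloxy)benzyl]butanedioyl}bis(4-isopropyl-1,3-oxazolidin-2-one) | CC(C)[C@H]1COC(=O)N1C(=O)[C@H](Cc1ccc(O[Si](C(C)C)(C(C)C)C(C)C)c(OC)c1)[C@H](C(=O)N1[C@@H](C(C)C)COC1=O)Cc1ccc(O[Si](C(C)C)(C(C)C)C(C)C)c(OC)c1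
F4 | step 6 | (5R,6R)-2-(4-methoxyphenyl)-5,6-bis[3-methoxy-4-(triisopropylsilyloxy)benzyl]-1,3-dioxepane | COc1ccc(C2OC[C@H](Cc3ccc(O[Si](C(C)C)(C(C)C)C(C)C)c(OC)c3)[C@H](CO2)Cc2ccc(O[Si](C(C)C)(C(C)C)C(C)C)c(OC)c2)cc1
F5 | step 6 | (2R,3R)-4-[(4-methoxybenzyl)oxy]-2,3-bis[3-methoxy-4-(triisopropylsilyloxy)benzyl]butan-1-ol | COc1ccc(COC[C@H](Cc2ccc(O[Si](C(C)C)(C(C)C)C(C)C)c(OC)c2)[C@H](CO)Cc2ccc(O[Si](C(C)C)(C(C)C)C(C)C)c(OC)c2)cc1
F6 | step 6 | (2R,3R)-4-[(4-methoxybenzyl)oxy]-2,3-bis[3-methoxy-4-(triisopropylsilyloxy)benzyl]butyl (E)-3-[3-methoxy-4-(triisopropylsilyloxy)phenyl]prop-2-enoate | COc1ccc(COC[C@H](Cc2ccc(O[Si](C(C)C)(C(C)C)C(C)C)c(OC)c2)[C@H](COC(=O)/C=C/c2ccc(O[Si](C(C)C)(C(C)C)C(C)C)c(OC)c2)Cc2ccc(O[Si](C(C)C)(C(C)C)C(C)C)c(OC)c2)cc1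
F7 | step 2 | 2-[3-methoxy-4-(triisopropylsilyloxy)phenyl]acetaldehyde | COc1cc(CC=O)ccc1O[Si](C(C)C)(C(C)C)C(C)C
F8 | step 2 | 2-[3-methoxy-4-(triisopropylsilyloxy)phenyl]ethanol | COc1cc(CCO)ccc1O[Si](C(C)C)(C(C)C)C(C)C
F9 | step 2 | 5-({2-[3-methoxy-4-(triisopropylsilyloxy)phenyl]ethyl}sulfanyl)-1-phenyl-1H-tetrazole | COc1cc(CCSc2nnnn2-c2ccccc2)ccc1O[Si](C(C)C)(C(C)C)C(C)C
F10 | step 2 | 5-({2-[3-methoxy-4-(triisopropylsilyloxy)phenyl]ethyl}sulfonyl)-1-phenyl-1H-tetrazole | COc1cc(CCS(=O)(=O)c2nnnn2-c2ccccc2)ccc1O[Si](C(C)C)(C(C)C)C(C)C
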